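**Retrosynthetic overview**
- The ten-membered carbocycle is closed last by ring-closing metathesis at C4=C5 (Z enforced by the furanone oxygen bridge); the C8 angelate goes on shortly before.
- The 3(2H)-furanone comes from 5-endo-dig cyclisation of an α'-hydroxy ynone, made by acetylide opening of a temporary C1→O8 α-hydroxy-γ-lactone.
- Key C7–C8 bond: the C8 aldehyde reacts as an acyl anion (Breslow intermediate, Stetter reaction) at C7 of a chiral butenolide; C8 is then set by Felkin–Anh reduction and C11 by lactone-enolate methylation.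
- Fragments: quaternary C10 from (S)-lactic acid (self-regeneration of the stereocentre); C6 from (S)-5-(hydroxymethyl)furan-2(5H)-one.
- Ring order: 12,6-lactone (chiral pool) → temporary C1 lactone → furanone → carbocycle.

Assumption: germacrane numbering is used (C1 ketone, C3–O–C10 furanone bridge, C4=C5, C6 lactone oxygen, C8 ester, C12 lactone carbonyl, C13/C14/C15 methyls); the target is the (4Z,6R,7R,8R,10R,11S) isomer.

**Step 1**
Reactants: 1 (S)-lactic acid
Product: 2 (2S,5S)-2-tert-butyl-5-methyl-1,3-dioxolan-4-one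
Conditions: pivalaldehyde, TsOH·H2O (cat.), H2SO4 (cat.), pentane, reflux (Dean–Stark); recrystallise at −78 °C
Reagents that add atoms: pivalaldehyde CC(C)(C)C=O
Why: acid-catalysed acetalisation under thermodynamic control gives mainly the cis acetal (t-Bu and Me cis), so the lactate stereocentre fixes the new acetal centre, which crystallisation upgrades (Seebach self-regeneration of stereocentres).

**Step 2**
Reactants: 2 (2S,5S)-2-tert-butyl-5-methyl-1,3-dioxolan-4-one
Product: 4 (2S,5R)-2-tert-butyl-5-methyl-5-(prop-2-en-1-yl)-1,3-dioxolan-4-one, via lithium enolate 3 (not isolated)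
Conditions: LiN(i-Pr)2, THF, −78 °C; allyl bromide, −78 → −20 °C
Reagents that add atoms: allyl bromide C=CCBr
Why: enolate alkylation occurs on the face anti to the t-Bu group, so the quaternary C10 centre is formed with net retention of the lactate configuration (Seebach alkylation).

**Step 3**
Reactants: 4 (2S,5R)-2-tert-butyl-5-methyl-5-(prop-2-en-1-yl)-1,3-dioxolan-4-one
Product: 6 2-[(2S,4R)-2-tert-butyl-4-methyl-5-oxo-1,3-dioxolan-4-yl]acetaldehyde, via ozonide 5 (not isolated)
Conditions: O3, CH2Cl2, −78 °C; Me2S, −78 °C → rt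
Reagents that add atoms: ozone [O-][O+]=O
Why: ozonolysis with reductive work-up cleaves only the terminal alkene and leaves both stereocentres untouched, giving the C8 aldehyde.

**Step 4**
Reactants: 7 (5S)-5-(hydroxymethyl)furan-2(5H)-one
Product: 8 (5S)-5-{[(triethylsilyl)oxy]methyl}furan-2(5H)-one
Conditions: Et3SiCl, imidazole, CH2Cl2, 0 °C
Reagents that add atoms: chlorotriethylsilane CC[Si](Cl)(CC)CC
Why: silylation of the primary alcohol gives a bulky C5–O group that later directs attack to the opposite face and can be oxidised directly to the aldehyde.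

**Step 5**
Reactants: 6 2-[(2S,4R)-2-tert-butyl-4-methyl-5-oxo-1,3-dioxolan-4-yl]acetaldehyde; 8 (5S)-5-{[(triethylsilyl)oxy]methyl}furan-2(5H)-one
Product: 9 (2S,5R)-2-tert-butyl-5-methyl-5-{2-oxo-2-[(2S,3S)-5-oxo-2-{[(triethylsilyl)oxy]methyl}oxolan-3-yl]ethyl}-1,3-dioxolan-4-one
Conditions: 3-benzyl-5-(2-hydroxyethyl)-4-methylthiazolium chloride (20 mol %), Et3N (40 mol %), 1,4-dioxane, 70 °C, slow addition of 6
Reagents that add atoms: none
Why: Proposed new method: the thiazol-2-ylidene converts aldehyde 6 into its Breslow enaminol (an acyl anion at C8), which adds 1,4 to the s-trans-locked butenolide 8 on the face anti to the CH2OSiEt3 group, setting C7 trans to C6 (the epimerisable C7–H also equilibrates to this trans isomer under Et3N), and the catalyst is then expelled; the closest known chemistry is the thiazolium-catalysed intermolecular Stetter reaction of aliphatic aldehydes with enoates and enones, together with the anti-selective conjugate addition of dithiane and nitronate acyl-anion equivalents to 5-(silyloxymethyl)butenolides.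

**Step 6**
Reactants: 9 (2S,5R)-2-tert-butyl-5-methyl-5-{2-oxo-2-[(2S,3S)-5-oxo-2-{[(triethylsilyl)oxy]methyl}oxolan-3-yl]ethyl}-1,3-dioxolan-4-one
Product: 11 (3R,5R)-3-hydroxy-3-methyl-5-[(2S,3R)-5-oxo-2-{[(triethylsilyl)oxy]methyl}oxolan-3-yl]oxolan-2-one, via hydroxy dioxolanone 10 (not isolated)
Conditions: LiBH(s-Bu)3 (1.1 equiv), THF, −78 °C; AcOH, −78 °C; then PPTS (cat.), PhMe, 40 °C
Reagents that add atoms: none
Why: Felkin–Anh reduction, in which the bulky hydride attacks the C8 ketone anti to the oxygen-bearing C6 arm of the C7 stereocentre and passes over H7, gives the 8R alcohol, which then lactonises onto the activated dioxolanone carbonyl with loss of pivalaldehyde, protecting O8 and freeing the C10 hydroxyl.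

**Step 7**
Reactants: 11 (3R,5R)-3-hydroxy-3-methyl-5-[(2S,3R)-5-oxo-2-{[(triethylsilyl)oxy]methyl}oxolan-3-yl]oxolan-2-one
Product: 14 (3S,4R,5S)-4-[(1R,3R)-1,3-dihydroxy-3,7-dimethyl-4-oxooct-7-en-5-yn-1-yl]-3-methyl-5-{[(triethylsilyl)oxy]methyl}oxolan-2-one, via dilithium enolate-alkoxide 12 (not isolated), via trilithium alkynyl lactolate 13 (not isolated)
Conditions: LiN(i-Pr)2 (2.05 equiv), THF, −78 °C; LiC≡CC(Me)=CH2 (1.5 equiv, from 2-methylbut-1-en-3-yne and n-BuLi), −78 → −40 °C; MeI, DMPU, −78 °C; AcOH, −78 °C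
Reagents that add atoms: 2-methylbut-1-en-3-yne C=C(C)C#C; iodomethane CI
Why: the base masks the enolisable C12 lactone as its lithium enolate, so the acetylide can add only to the non-enolisable α-oxy lactone carbonyl C1 (acetylide addition to a lactone, stable lactolate), after which MeI alkylates the enolate on the face anti to the C7 side chain and sets C11 with the methyl trans to C7 (lactone enolate alkylation), and cold protonation releases the α'-hydroxy ynone.

**Step 8**
Reactants: 14 (3S,4R,5S)-4-[(1R,3R)-1,3-dihydroxy-3,7-dimethyl-4-oxooct-7-en-5-yn-1-yl]-3-methyl-5-{[(triethylsilyl)oxy]methyl}oxolan-2-one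
Product: 15 (3S,4R,5S)-4-{(1R)-1-hydroxy-2-[(2R)-2-methyl-3-oxo-5-(prop-1-en-2-yl)-2,3-dihydrofuran-2-yl]ethyl}-3-methyl-5-{[(triethylsilyl)oxy]methyl}oxolan-2-one
Conditions: Ph3PAuNTf2 (5 mol %), CH2Cl2, rt
Reagents that add atoms: none
Why: the monovalent gold π-acid activates the ynone for 5-endo-dig oxa-Michael attack of the tertiary C10 hydroxyl on C3 (the C8 hydroxyl could only close a seven-membered ring), giving the 3(2H)-furanone under neutral conditions without touching C10.

**Step 9**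
Reactants: 15 (3S,4R,5S)-4-{(1R)-1-hydroxy-2-[(2R)-2-methyl-3-oxo-5-(prop-1-en-2-yl)-2,3-dihydrofuran-2-yl]ethyl}-3-methyl-5-{[(triethylsilyl)oxy]methyl}oxolan-2-one
Product: 16 (1R)-2-[(2R)-2-methyl-3-oxo-5-(prop-1-en-2-yl)-2,3-dihydrofuran-2-yl]-1-[(2S,3R,4S)-4-methyl-5-oxo-2-{[(triethylsilyl)oxy]methyl}oxolan-3-yl]ethyl (2Z)-2-methylbut-2-enoate
Conditions: angelic acid, 2,4,6-Cl3C6H2COCl, Et3N, PhMe, rt; then 15, 80 °C
Reagents that add atoms: angelic acid C/C=C(/C)C(=O)O
Why: Yamaguchi-type mixed-anhydride esterification without a nucleophilic catalyst acylates the hindered C8 hydroxyl at the angeloyl carbonyl without Z→E isomerisation, and the 12,6-lactone does not migrate because the alternative 12,8-lactone would be cis-disubstituted.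

**Step 10**
Reactants: 16 (1R)-2-[(2R)-2-methyl-3-oxo-5-(prop-1-en-2-yl)-2,3-dihydrofuran-2-yl]-1-[(2S,3R,4S)-4-methyl-5-oxo-2-{[(triethylsilyl)oxy]methyl}oxolan-3-yl]ethyl (2Z)-2-methylbut-2-enoate
Product: 17 (1R)-1-[(2S,3R,4S)-2-formyl-4-methyl-5-oxooxolan-3-yl]-2-[(2R)-2-methyl-3-oxo-5-(prop-1-en-2-yl)-2,3-dihydrofuran-2-yl]ethyl (2Z)-2-methylbut-2-enoate
Conditions: (COCl)2, DMSO, CH2Cl2, −78 → −30 °C; Et3N, −78 → 0 °C
Reagents that add atoms: none
Why: Swern oxidation applied directly to the primary triethylsilyl ether, where the chlorosulfonium salt cleaves the Si–O bond to the alkoxysulfonium ion and Et3N then gives the C5 aldehyde without a separate desilylation and without epimerising C6 at low temperature.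

**Step 11**
Reactants: 17 (1R)-1-[(2S,3R,4S)-2-formyl-4-methyl-5-oxooxolan-3-yl]-2-[(2R)-2-methyl-3-oxo-5-(prop-1-en-2-yl)-2,3-dihydrofuran-2-yl]ethyl (2Z)-2-methylbut-2-enoate
Product: 18 (1R)-1-[(2R,3R,4S)-2-ethenyl-4-methyl-5-oxooxolan-3-yl]-2-[(2R)-2-methyl-3-oxo-5-(prop-1-en-2-yl)-2,3-dihydrofuran-2-yl]ethyl (2Z)-2-methylbut-2-enoate
Conditions: Ph3PCH3Br, KN(SiMe3)2, THF, 0 °C; then 17, −78 → 0 °C
Reagents that add atoms: methyltriphenylphosphonium bromide C[P+](c1ccccc1)(c1ccccc1)c1ccccc1.[Br-]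
Why: Wittig methylenation of the aldehyde at −78 °C is faster than enolisation of the α-acyloxy aldehyde, so C6 keeps its configuration and the esters and the vinylogous-ester carbonyl are not attacked.

**Step 12**
Reactants: 18 (1R)-1-[(2R,3R,4S)-2-ethenyl-4-methyl-5-oxooxolan-3-yl]-2-[(2R)-2-methyl-3-oxo-5-(prop-1-en-2-yl)-2,3-dihydrofuran-2-yl]ethyl (2Z)-2-methylbut-2-enoate
Product: 19 target CNP0278264.1 (4Z,6R,7R,8R,10R,11S)-8-angeloyloxy-1-oxo-3,10-epoxygermacra-2,4-dien-12,6-olide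
Conditions: second-generation Hoveyda–Grubbs catalyst (15 mol %), 1,4-benzoquinone (20 mol %), PhMe (2 mM), 90 °C
Reagents that add atoms: none
Why: ring-closing metathesis, in which ruthenium loads on the monosubstituted C6 vinyl group and closes onto the isopropenyl group with loss of ethylene, forms the trisubstituted C4=C5 bond, which can only be Z because the furanone oxygen bridge places it in a nine-membered ring; the trisubstituted, electron-poor angelate alkene does not take part.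

**Compound list**
1 | (S)-lactic acid | C[C@H](O)C(=O)O | starting material
2 | (2S,5S)-2-tert-butyl-5-methyl-1,3-dioxolan-4-one | C[C@@H]1O[C@H](C(C)(C)C)OC1=O | intermediate
3 | lithium (2S)-2-tert-butyl-5-methyl-1,3-dioxol-4-olate (lithium enolate of 2) | CC1=C([O-])O[C@@H](C(C)(C)C)O1.[Li+] | intermediate (not isolated)
4 | (2S,5R)-2-tert-butyl-5-methyl-5-(prop-2-en-1-yl)-1,3-dioxolan-4-one | C[C@]1(CC=C)O[C@H](C(C)(C)C)OC1=O | intermediate
5 | (2S,5R)-2-tert-butyl-5-methyl-5-(1,2,4-trioxolan-3-ylmethyl)-1,3-dioxolan-4-one (ozonide, mixture at the trioxolane carbon) | C[C@]1(CC2OOCO2)O[C@H](C(C)(C)C)OC1=O | intermediate (not isolated)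
6 | 2-[(2S,4R)-2-tert-butyl-4-methyl-5-oxo-1,3-dioxolan-4-yl]acetaldehyde | C[C@]1(CC=O)O[C@H](C(C)(C)C)OC1=O | intermediate
7 | (5S)-5-(hydroxymethyl)furan-2(5H)-one | OC[C@H]1OC(=O)C=C1 | starting material
8 | (5S)-5-{[(triethylsilyl)oxy]methyl}furan-2(5H)-one | CC[Si](CC)(CC)OC[C@H]1OC(=O)C=C1 | intermediate
9 | (2S,5R)-2-tert-butyl-5-methyl-5-{2-oxo-2-[(2S,3S)-5-oxo-2-{[(triethylsilyl)oxy]methyl}oxolan-3-yl]ethyl}-1,3-dioxolan-4-one | CC[Si](CC)(CC)OC[C@H]1OC(=O)C[C@@H]1C(=O)C[C@@]2(C)O[C@H](C(C)(C)C)OC2=O | intermediate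
10 | (2S,5R)-2-tert-butyl-5-{(2R)-2-hydroxy-2-[(2S,3R)-5-oxo-2-{[(triethylsilyl)oxy]methyl}oxolan-3-yl]ethyl}-5-methyl-1,3-dioxolan-4-one | CC[Si](CC)(CC)OC[C@H]1OC(=O)C[C@@H]1[C@H](O)C[C@@]2(C)O[C@H](C(C)(C)C)OC2=O | intermediate (not isolated)
11 | (3R,5R)-3-hydroxy-3-methyl-5-[(2S,3R)-5-oxo-2-{[(triethylsilyl)oxy]methyl}oxolan-3-yl]oxolan-2-one | CC[Si](CC)(CC)OC[C@H]1OC(=O)C[C@@H]1[C@H]2C[C@@](C)(O)C(=O)O2 | intermediate
12 | dilithium enolate-alkoxide of 11 (C12 lactone enolate, C10 alkoxide) | CC[Si](CC)(CC)OC[C@H]1OC([O-])=C[C@@H]1[C@H]2C[C@@](C)([O-])C(=O)O2.[Li+].[Li+] | intermediate (not isolated)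
13 | trilithium alkynyl lactolate (acetylide adduct at C1 of 12, mixture at C1) | CC[Si](CC)(CC)OC[C@H]1OC([O-])=C[C@@H]1[C@H]2C[C@@](C)([O-])C([O-])(C#CC(C)=C)O2.[Li+].[Li+].[Li+] | intermediate (not isolated)
14 | (3S,4R,5S)-4-[(1R,3R)-1,3-dihydroxy-3,7-dimethyl-4-oxooct-7-en-5-yn-1-yl]-3-methyl-5-{[(triethylsilyl)oxy]methyl}oxolan-2-one | CC[Si](CC)(CC)OC[C@H]1OC(=O)[C@@H](C)[C@@H]1[C@H](O)C[C@@](C)(O)C(=O)C#CC(C)=C | intermediate
15 | (3S,4R,5S)-4-{(1R)-1-hydroxy-2-[(2R)-2-methyl-3-oxo-5-(prop-1-en-2-yl)-2,3-dihydrofuran-2-yl]ethyl}-3-methyl-5-{[(triethylsilyl)oxy]methyl}oxolan-2-one | CC[Si](CC)(CC)OC[C@H]1OC(=O)[C@@H](C)[C@@H]1[C@H](O)C[C@@]2(C)OC(=CC2=O)C(C)=C | intermediate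
16 | (1R)-2-[(2R)-2-methyl-3-oxo-5-(prop-1-en-2-yl)-2,3-dihydrofuran-2-yl]-1-[(2S,3R,4S)-4-methyl-5-oxo-2-{[(triethylsilyl)oxy]methyl}oxolan-3-yl]ethyl (2Z)-2-methylbut-2-enoate | CC[Si](CC)(CC)OC[C@H]1OC(=O)[C@@H](C)[C@@H]1[C@H](OC(=O)/C(C)=C\C)C[C@@]2(C)OC(=CC2=O)C(C)=C | intermediate
17 | (1R)-1-[(2S,3R,4S)-2-formyl-4-methyl-5-oxooxolan-3-yl]-2-[(2R)-2-methyl-3-oxo-5-(prop-1-en-2-yl)-2,3-dihydrofuran-2-yl]ethyl (2Z)-2-methylbut-2-enoate | O=C[C@H]1OC(=O)[C@@H](C)[C@@H]1[C@H](OC(=O)/C(C)=C\C)C[C@@]2(C)OC(=CC2=O)C(C)=C | intermediate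
18 | (1R)-1-[(2R,3R,4S)-2-ethenyl-4-methyl-5-oxooxolan-3-yl]-2-[(2R)-2-methyl-3-oxo-5-(prop-1-en-2-yl)-2,3-dihydrofuran-2-yl]ethyl (2Z)-2-methylbut-2-enoate | C=C[C@H]1OC(=O)[C@@H](C)[C@@H]1[C@H](OC(=O)/C(C)=C\C)C[C@@]2(C)OC(=CC2=O)C(C)=C | intermediate
19 | CNP0278264.1, (4Z,6R,7R,8R,10R,11S)-8-angeloyloxy-1-oxo-3,10-epoxygermacra-2,4-dien-12,6-olide | C/C=C(/C)C(=O)O[C@@H]1C[C@@]2(C)OC(=CC2=O)/C(C)=C\[C@H]2OC(=O)[C@@H](C)[C@@H]21 | target

**Step count and risks**

Total steps: 12. Longest linear sequence: 11 (steps 1–3 and 5–12, from (S)-lactic acid).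

Steps most likely to fail:

Step 5 (carbene-catalysed union). Intermolecular Stetter additions to β-substituted cyclic enoates are not established. Acyloin formation from 6, or amine-induced racemisation of 8 through its dienolate, could win. Fallback, setting out from 6 and 8 and coming back at 9: switch from the closed-shell carbene pathway to an open-shell acyl donor. Irradiate 6 (1.5 equiv) and 8 with (Bu4N)4W10O32 (2 mol %) in MeCN at 390 nm and rt. Hydrogen-atom abstraction from the formyl C–H gives the nucleophilic acyl radical, which adds to C7 of 8 anti to the silyloxymethyl group; back hydrogen transfer closes the cycle. This is base-free and gives 9 directly; it makes no new compound (F0).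

Step 6 (configuration at C8). The Felkin–Anh preference rests on the C6 arm acting as the large group and may be eroded or reversed by the remote C10 acetal oxygen. Fallback, setting out from 9 and coming back at 11: if the hydride adds mainly to the other face, leave out the PPTS treatment and isolate the (8S)-alcohol, (2S,5R)-2-tert-butyl-5-{(2S)-2-hydroxy-2-[(2S,3R)-5-oxo-2-{[(triethylsilyl)oxy]methyl}oxolan-3-yl]ethyl}-5-methyl-1,3-dioxolan-4-one F1. Invert it by Mitsunobu displacement (4-nitrobenzoic acid, PPh3, DIAD, THF, 0 °C) to the (8R)-ester, (1R)-2-[(2S,4R)-2-tert-butyl-4-methyl-5-oxo-1,3-dioxolan-4-yl]-1-[(2S,3R)-5-oxo-2-{[(triethylsilyl)oxy]methyl}oxolan-3-yl]ethyl 4-nitrobenzoate F2. Brief K2CO3/MeOH at 0 °C then removes the nitrobenzoate, and the liberated (8R)-alkoxide closes onto the dioxolanone to give 11.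

Step 7 (one-flask alkynylation and methylation). Three anionic sites and two lactones are handled in one flask. Slow acetylide addition next to the C10 alkoxide, or over-methylation, would lower the yield. Fallback, setting out from 11 and coming back at 14: run the two events separately and rely on reagent chemoselectivity instead of enolate masking. Form 12, add MeI and quench to isolate the methylated bis-lactone, (3R,5R)-3-hydroxy-3-methyl-5-[(2S,3R,4S)-4-methyl-5-oxo-2-{[(triethylsilyl)oxy]methyl}oxolan-3-yl]oxolan-2-one F3. Then treat it with Cl2CeC≡CC(Me)=CH2 (3 equiv, from the lithium acetylide and CeCl3) in THF at −78 °C. The weakly basic trivalent cerium acetylide adds to the α-oxygenated, non-enolisable lactone carbonyl without enolising or epimerising the C12 lactone; cold AcOH quench gives 14.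

**Further compounds**
F0 | step 5 | none | none
F1 | step 6 | (2S,5R)-2-tert-butyl-5-{(2S)-2-hydroxy-2-[(2S,3R)-5-oxo-2-{[(triethylsilyl)oxy]methyl}oxolan-3-yl]ethyl}-5-methyl-1,3-dioxolan-4-one | CC[Si](CC)(CC)OC[C@H]1OC(=O)C[C@@H]1[C@@H](O)C[C@@]2(C)O[C@H](C(C)(C)C)OC2=O
F2 | step 6 | (1R)-2-[(2S,4R)-2-tert-butyl-4-methyl-5-oxo-1,3-dioxolan-4-yl]-1-[(2S,3R)-5-oxo-2-{[(triethylsilyl)oxy]methyl}oxolan-3-yl]ethyl 4-nitrobenzoate | CC[Si](CC)(CC)OC[C@H]1OC(=O)C[C@@H]1[C@H](OC(=O)c3ccc(cc3)[N+](=O)[O-])C[C@@]2(C)O[C@H](C(C)(C)C)OC2=O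
F3 | step 7 | (3R,5R)-3-hydroxy-3-methyl-5-[(2S,3R,4S)-4-methyl-5-oxo-2-{[(triethylsilyl)oxy]methyl}oxolan-3-yl]oxolan-2-one | CC[Si](CC)(CC)OC[C@H]1OC(=O)[C@@H](C)[C@@H]1[C@H]2C[C@@](C)(O)C(=O)O2
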